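## Retrosynthetic overview

- **Feature.** The fifteen core carbons of the hydroazulene are an unbroken farnesyl chain with two extra C–C bonds. Ring CH2 C10 to the methyl-bearing quaternary C1 (farnesyl C1–C7) closes the cycloheptene. Ring-fusion C5 to the isopropyl-bearing C4 (farnesyl C6–C10) closes the cyclopentane.
- **Late bonds.** The C6 ester comes from jaeschkeanadiol and veratric acid. The 6α-carbinol comes from the trans-fused 4β-hydroxy-6-ketone by hydroxyl-directed reduction.
- **Oxygens.** C5–H and C6–O come from radical opening of the 5β,6β-epoxide of the 4β-allylic alcohol. C4–O comes from a singlet-oxygen ene reaction on the tetrasubstituted C4=C5 olefin of daucene, so this olefin is the handle for both oxygens.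
- **Why no C6 enone relay.** Radical allylic oxidation cannot tell C6 from C3, C7 and C10. A C5 enolate would probably be protonated anti to the isopropyl group, which gives the cis ring fusion.
- **Rings.** Daucene comes from (2E,6E)-farnesyl diphosphate by one enzymatic cationic bicyclisation that forms the seven- and five-membered rings in one asynchronous event. Farnesol gives the diphosphate in two steps.

Key step: step 3

Numbering and faces: daucane numbering is used (C1 quaternary carbon, C2 and C3 ring CH2, C4 isopropyl-bearing carbon, C5 ring fusion, C6 ester carbon, C7 CH2, C8=C9 olefin, C10 CH2); β is the face of the C1 methyl group.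

Assumption: a recombinant cyclase that gives dauca-4,8-diene as its main product with the 1R fold is taken as available by screening of daucane-forming homologues or by active-site mutagenesis.

## Route

Step 1
Reactants: 1 (2E,6E)-farnesol
Product: 2 (2E,6E)-farnesyl chloride
Conditions: NCS, Me2S, CH2Cl2, −30 → 0 °C
Reagents that add atoms: N-chlorosuccinimide, O=C1CCC(=O)N1Cl
Why: Corey–Kim-type chlorination, in which chloride displaces the alkoxysulfonium salt of the allylic alcohol at the primary carbon without allylic transposition or loss of E geometry; no stereocentre is formed.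

Step 2
Reactants: 2 (2E,6E)-farnesyl chloride
Product: 3 (2E,6E)-farnesyl diphosphate, isolated and used as the triammonium salt (drawn as the free acid)
Conditions: (n-Bu4N)3HP2O7, MeCN, rt; then cation exchange resin (NH4+ form), aq NH4HCO3/i-PrOH; cellulose chromatography
Reagents that add atoms: tris(tetrabutylammonium) hydrogen diphosphate, CCCC[N+](CCCC)(CCCC)CCCC.CCCC[N+](CCCC)(CCCC)CCCC.CCCC[N+](CCCC)(CCCC)CCCC.OP(=O)([O-])OP(=O)([O-])[O-]
Why: SN2 displacement of the primary allylic chloride by the acetonitrile-soluble diphosphate anion gives the diphosphate ester directly, without transposition or E/Z scrambling, and exchange to the ammonium form makes it water-soluble for the enzyme; no stereocentre is formed.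

Step 3
Reactants: 3 (2E,6E)-farnesyl diphosphate
Product: 4 daucene, (1R)-dauca-4,8-diene
Conditions: recombinant daucene synthase (His6-tagged, from E. coli), MgCl2 (10 mM), HEPES pH 7.5, DTT, 10 % glycerol, pentane overlay, 30 °C
Reagents that add atoms: none
Why: The magnesium ions held by the aspartate-rich motifs pull off the diphosphate, which is returned to C3 and released again so that the C2–C3 bond can rotate and the cisoid allylic cation needed for a Z olefin inside a seven-membered ring is formed (farnesyl numbering in this line). C1 of that cation bonds to C7 of the central olefin while C6 bonds to C10 of the distal olefin in one asynchronous event that never parks charge on secondary C6, the resulting C11 cation takes a 1,2-hydride from C10, and loss of the C6 proton leaves the tetrasubstituted olefin. The closest known reaction type is the conversion of farnesyl diphosphate into daucane hydrocarbons and alcohols by class-one (ionisation-initiated) sesquiterpene cyclases. The cycloheptene closes in the 7-endo-trig mode on the C6=C7 olefin and the cyclopentane in the 5-exo-trig mode on the C10=C11 olefin. The one stereocentre that survives, quaternary C7 (daucane C1, R), is fixed by the face of the 6E olefin that the pocket turns towards C1, so it is under enzyme and not substrate control. The step needs 1,7- in place of 1,6-, 1,10- or 1,11-closure and proton loss from C6 in place of water capture; the substrate helps only through its 6E geometry and the three-atom spacer that holds the nucleophilic C10=C11 olefin next to C6 and makes the second closure Markovnikov, and the rest is secured by the fold imposed by the pocket and by the bound diphosphate as base.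

Step 4
Reactants: 4 daucene
Product: 6 (1R,4R)-dauca-5,8-dien-4-ol (4β-OH), via 4β-hydroperoxide 5 (not isolated)
Conditions: O2, tetraphenylporphyrin (cat.), visible light, CH2Cl2, −20 °C, stopped when 4 is consumed; then PPh3, −20 °C → rt
Reagents that add atoms: oxygen (used as singlet oxygen), O=O
Why: Schenck ene reaction, in which singlet oxygen picks the more electron-rich tetrasubstituted C4=C5 olefin and bonds at C4, remote from quaternary C1 (the known preference for abstraction geminal to the largest substituent), so only a C6 hydrogen is available; because the C1–C10 bond holds the seven-membered ring on the α face, only H-6β is aligned with the π system, the suprafacial process should place oxygen on the β face of C4 (4R), and PPh3 reduces the O–O bond with retention.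

Step 5
Reactants: 6 (1R,4R)-dauca-5,8-dien-4-ol
Product: 7 (1R,4R,5S,6R)-5,6-epoxydauc-8-en-4-ol (4β-OH, 5β,6β-epoxide)
Conditions: VO(acac)2 (5 mol %), t-BuOOH (decane), toluene, 0 °C → rt
Reagents that add atoms: tert-butyl hydroperoxide, CC(C)(C)OO
Why: Hydroxyl-directed epoxidation, in which the vanadate ester of the tertiary allylic alcohol delivers oxygen to the neighbouring C5=C6 olefin on the face of the hydroxyl (β), which sets C5 and C6 and leaves the remote, undirected C8=C9 olefin untouched.

Step 6
Reactants: 7 (1R,4R,5S,6R)-5,6-epoxydauc-8-en-4-ol
Product: 8 (1R,4R,5S,6R)-dauc-8-ene-4,6-diol (4β-OH, 5α-H, 6β-OH; 6-epi-jaeschkeanadiol)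
Conditions: Cp2TiCl2 (2.5 equiv), Zn dust, THF, rt; then 7, 1,4-cyclohexadiene (10 equiv), THF, −20 °C → rt; aq NaH2PO4
Reagents that add atoms: none
Why: Nugent–RajanBabu reductive epoxide opening, of the kind that turns trisubstituted 2,3-epoxy alcohols into 1,3-diols: Cp2TiCl (trivalent titanium) cleaves the C5–O bond to the tertiary C5 radical while C6 keeps its β-oxygen as a bulky titanium alkoxide, and because that alkoxide, the C4 oxygen and the C1 methyl group all cover the β face, 1,4-cyclohexadiene should hand its hydrogen to C5 from the α face and so set the trans ring fusion (5S).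

Step 7
Reactants: 8 (1R,4R,5S,6R)-dauc-8-ene-4,6-diol
Product: 9 (1R,4R,5R)-4-hydroxydauc-8-en-6-one (4β-OH, 5α-H, trans-fused)
Conditions: Dess–Martin periodinane, CH2Cl2, 0 °C → rt
Reagents that add atoms: none
Why: Dess–Martin oxidation takes only the secondary alcohol and runs without base, so C5 is not epimerised, the β,γ-olefin C8=C9 is not drawn into conjugation and the tertiary β-hydroxyl is neither eliminated nor lost by retro-aldol cleavage.

Step 8
Reactants: 9 (1R,4R,5R)-4-hydroxydauc-8-en-6-one
Product: 10 jaeschkeanadiol, (1R,4R,5S,6S)-dauc-8-ene-4,6-diol (4β-OH, 5α-H, 6α-OH)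
Conditions: Me4NBH(OAc)3, MeCN/AcOH (1:1), −30 °C
Reagents that add atoms: none
Why: Evans–Saksena hydroxyl-directed reduction, in which the 4β-hydroxyl replaces an acetate on boron and the hydride passes through a six-membered transition state to the β face of the C6 ketone, which gives the 6α-alcohol (6S); the reagent is too weak to reduce the ketone without this anchoring.

Step 9
Reactants: 10 jaeschkeanadiol; 11 3,4-dimethoxybenzoic acid (veratric acid)
Product: 12 jaeschkeanadiol veratrate, (1R,4R,5S,6S)-4-hydroxydauc-8-en-6-yl 3,4-dimethoxybenzoate (CNP0153023.1)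
Conditions: DCC, DMAP (cat.), CH2Cl2, rt
Reagents that add atoms: none
Why: Steglich esterification acylates the secondary 6α-hydroxyl with retention at C6, while the tertiary 4β-hydroxyl is too hindered to react; no stereocentre is touched.

## Compound list

1 | (2E,6E)-farnesol | CC(C)=CCC/C(C)=C/CC/C(C)=C/CO | starting material
2 | (2E,6E)-farnesyl chloride | CC(C)=CCC/C(C)=C/CC/C(C)=C/CCl | intermediate
3 | (2E,6E)-farnesyl diphosphate (free acid drawn, used as triammonium salt) | CC(C)=CCC/C(C)=C/CC/C(C)=C/COP(=O)(O)OP(=O)(O)O | intermediate
4 | daucene, (1R)-dauca-4,8-diene | CC(C)C1=C2CCC(C)=CC[C@@]2(C)CC1 | intermediate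
5 | (1R,4R)-4-hydroperoxydauca-5,8-diene (4β-OOH) | CC1=CC[C@@]2(C)CC[C@@](OO)(C(C)C)C2=CC1 | intermediate
6 | (1R,4R)-dauca-5,8-dien-4-ol (4β-OH) | CC1=CC[C@@]2(C)CC[C@@](O)(C(C)C)C2=CC1 | intermediate
7 | (1R,4R,5S,6R)-5,6-epoxydauc-8-en-4-ol (4β-OH, 5β,6β-epoxide) | CC1=CC[C@@]2(C)CC[C@@](O)(C(C)C)[C@]23O[C@@H]3C1 | intermediate
8 | (1R,4R,5S,6R)-dauc-8-ene-4,6-diol (6-epi-jaeschkeanadiol) | O[C@@H]1CC(C)=CC[C@@]2(C)CC[C@@](O)(C(C)C)[C@H]12 | intermediate
9 | (1R,4R,5R)-4-hydroxydauc-8-en-6-one (trans-fused) | O=C1CC(C)=CC[C@@]2(C)CC[C@@](O)(C(C)C)[C@H]12 | intermediate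
10 | jaeschkeanadiol, (1R,4R,5S,6S)-dauc-8-ene-4,6-diol | O[C@H]1CC(C)=CC[C@@]2(C)CC[C@@](O)(C(C)C)[C@H]12 | intermediate
11 | 3,4-dimethoxybenzoic acid | COc1ccc(C(=O)O)cc1OC | starting material
12 | jaeschkeanadiol veratrate, [(3R,3aS,4S,8aR)-3-hydroxy-6,8a-dimethyl-3-(propan-2-yl)-1,2,3,3a,4,5,8,8a-octahydroazulen-4-yl] 3,4-dimethoxybenzoate | COc1ccc(C(=O)O[C@H]2CC(C)=CC[C@@]3(C)CC[C@@](O)(C(C)C)[C@H]23)cc1OC | target

Total step count: 9
Longest linear sequence: 9 steps (1 → 12)

## Steps most likely to fail

**Step 3.**
- **What may go wrong:** The cyclase may quench the cation cascade early or at another position. That means other olefin isomers, water capture, or competing 1,6-, 1,10- or 1,11-closures. It may also fold the chain in the mirror-image sense or turn over too slowly for preparative work.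
- **Fallback (sets out from 3, comes back at 4):** 3 is given to a cyclase that ends the same 1,7/6,10 cascade by two hydride shifts and water capture. This gives carotol F1, (1R,4R,5S)-dauc-8-en-5-ol. The same alcohol, with the same C1 configuration, is the main sesquiterpene alcohol of commercial carrot seed oil and can be taken from there if no enzyme performs. SOCl2 in pyridine at 0 °C then removes the 5β-hydroxyl together with the antiperiplanar 4α-hydrogen. The tetrasubstituted olefin of 4 is thus formed by chemical and not by enzymatic proton loss.

**Step 4.**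
- **What may go wrong:** Oxygen may be delivered to C5 with loss of a C3 hydrogen, the ene reaction may take the α face, or the C8=C9 olefin may be oxidised as well.
- **Fallback (sets out from 6 as the step delivers it, comes back at 6 as the single 4β isomer):** This replaces substrate control at C4 by a reagent-controlled relay. The starting material is 6 mixed with its 4α-epimer F2.
  - Pyridinium chlorochromate, [C5H5NH][CrO3Cl], in CH2Cl2 (Babler–Dauben oxidative transposition) turns both epimers into dauca-4,8-dien-6-one F3 and erases C4.
  - Corey–Bakshi–Shibata reduction with the (S)-B-methyl oxazaborolidine and catecholborane in toluene at −78 °C treats the fully substituted alkenyl side as the large group. It should give (6R)-dauca-4,8-dien-6-ol F4 (6β-OH).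
  - VO(acac)2/t-BuOOH passes this configuration on to the olefin and gives 4β,5β-epoxydauc-8-en-6β-ol F5.
  - Dess–Martin oxidation gives 4β,5β-epoxydauc-8-en-6-one F6.
  - Wharton transposition (N2H4·H2O, cat. AcOH, MeOH) keeps the C4–O bond and returns 6.

**Step 6.**
- **What may go wrong:** Hydrogen may be transferred to the wrong face of the C5 radical. The radical may also be captured by a second Cp2TiCl, after which a neighbouring oxygen is lost.
- **Fallback (sets out from 6, comes back at 10, bypasses steps 5 to 8):** This sets C5–H and C6–O together by a stereospecific syn addition.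
  - The accessible C8=C9 olefin is masked with pyridinium tribromide (1 equiv, CH2Cl2, −40 °C) as the trans-8β,9α-dibromide F7; its configuration is immaterial.
  - The C5=C6 olefin is spared because it lies between two fully substituted carbons and is deactivated by the allylic oxygen.
  - Bromo-ether formation is excluded because it would place an E olefin in a six-membered ring.
  - BH3·THF then adds across C5=C6 with boron at C6, from the α face and away from the C1 methyl group and the C4 borate.
  - NaBO3 oxidation with retention gives the dibromo diol F8 (5α-H, 6α-OH).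
  - Zn dust in AcOH/Et2O restores the olefin and gives 10.

## Further compounds

F1 | step 3 | carotol, (1R,4R,5S)-dauc-8-en-5-ol | CC1=CC[C@]2(CC[C@@H]([C@]2(CC1)O)C(C)C)C
F2 | step 4 | (1R,4S)-dauca-5,8-dien-4-ol (4α-OH epimer of 6) | CC1=CC[C@@]2(C)CC[C@](O)(C(C)C)C2=CC1
F3 | step 4 | (1R)-dauca-4,8-dien-6-one | CC(C)C1=C2C(=O)CC(C)=CC[C@@]2(C)CC1
F4 | step 4 | (1R,6R)-dauca-4,8-dien-6-ol (6β-OH) | CC(C)C1=C2[C@H](O)CC(C)=CC[C@@]2(C)CC1
F5 | step 4 | 4β,5β-epoxydauc-8-en-6β-ol | CC(C)[C@]12CC[C@]3(C)CC=C(C)C[C@@H](O)[C@@]31O2
F6 | step 4 | 4β,5β-epoxydauc-8-en-6-one | CC(C)[C@]12CC[C@]3(C)CC=C(C)CC(=O)[C@@]31O2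
F7 | step 6 | 8β,9α-dibromodauc-5-en-4β-ol | C[C@@]1(Br)[C@@H](Br)C[C@@]2(C)CC[C@@](O)(C(C)C)C2=CC1
F8 | step 6 | 8β,9α-dibromodaucane-4β,6α-diol (5α-H) | C[C@@]1(Br)[C@@H](Br)C[C@@]2(C)CC[C@@](O)(C(C)C)[C@@H]2[C@@H](O)C1
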